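**Plan**
- The side chain is numbered C1' (OCH2) to C8' (=CH2). The retrosynthesis cuts the aryl ether O–C1', then C1'–C2' together with C3'–CH3, then C3'–C4', and traces C7' back to an ester carbon.
- Enabling feature: the C2'=C3' alkene is E-trisubstituted with its C3' methyl on the same side as C1'. This is the pattern left by syn addition of methyl and metal to a terminal C2'≡C3' alkyne followed by one-carbon capture at C2'. No ring forms in this event; the coumarin bicycle is bought intact.
- Forward order: tartrate acetonide diester → mono-alcohol → methyl ketone → isopropenyl → triflate → silylpropargyl → enyne diol → bis-silyl ether → methylalumination/hydroxymethylation → Mitsunobu coupling to the coumarin → desilylation.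
- Stereochemistry: C5' and C6' are the two carbinol carbons of L-tartaric acid and no bond to them is broken. They are R,R in the tartrate and S,S in the target only because CIP priorities change. The alkene geometry comes from the syn carbometalation.

Key step: step 8

Remark: dimethyl 2,3-O-isopropylidene-L-tartrate (the acetonide of dimethyl L-tartrate) and 7-hydroxy-8-methoxycoumarin are taken as purchased materials.

Step 1
Reactants: 1 dimethyl (4R,5R)-2,2-dimethyl-1,3-dioxolane-4,5-dicarboxylate
Product: 2 methyl (4R,5S)-5-(hydroxymethyl)-2,2-dimethyl-1,3-dioxolane-4-carboxylate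
Conditions: NaBH4 (0.6 equiv), MeOH, −10 to 0 °C; aq. NH4Cl
Reagents that add atoms: none
Why: Partial borohydride reduction of an α-alkoxy diester: the diester is more electrophilic than the mono-reduced alkoxyborate and offers two equivalent (C2-related) ester groups, so a limited hydride charge at low temperature should stop mainly at the mono-alcohol, leaving the acetonide and both stereocentres untouched.

Step 2
Reactants: 2 methyl (4R,5S)-5-(hydroxymethyl)-2,2-dimethyl-1,3-dioxolane-4-carboxylate
Product: 4 1-[(4R,5S)-5-(hydroxymethyl)-2,2-dimethyl-1,3-dioxolan-4-yl]ethan-1-one, via hydroxy Weinreb amide 3 (not isolated)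
Conditions: MeNH(OMe)·HCl (1.5 equiv), i-PrMgCl (4 equiv), THF, −20 °C; then MeMgBr (3 equiv), −20 to 0 °C; aq. NH4Cl
Reagents that add atoms: methylmagnesium bromide, C[Mg]Br; N,O-dimethylhydroxylamine hydrochloride, CNOC.Cl (its atoms stay only in 3)
Why: Ester aminolysis by the chloromagnesium amide followed by the Weinreb ketone synthesis: the hydroxyl travels as its magnesium alkoxide, the chelated tetrahedral adduct blocks a second methyl addition, and the ketone is released only on work-up, so the α-centre in the favoured trans-dioxolane should not epimerise.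

Step 3
Reactants: 4 1-[(4R,5S)-5-(hydroxymethyl)-2,2-dimethyl-1,3-dioxolan-4-yl]ethan-1-one
Product: 5 [(4S,5S)-2,2-dimethyl-5-(prop-1-en-2-yl)-1,3-dioxolan-4-yl]methanol
Conditions: Ph3PCH3Br (3.0 equiv), KOt-Bu (2.9 equiv), THF, 0 °C to rt
Reagents that add atoms: methyltriphenylphosphonium bromide, C[P+](c1ccccc1)(c1ccccc1)c1ccccc1.[Br-]
Why: Wittig methylenation of a methyl ketone with excess ylide to cover the free hydroxyl; addition to the unhindered ketone should outrun enolisation, and the switch of the ring-carbon descriptor from R to S is only a change of CIP priorities.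

Step 4
Reactants: 5 [(4S,5S)-2,2-dimethyl-5-(prop-1-en-2-yl)-1,3-dioxolan-4-yl]methanol
Product: 6 [(4S,5S)-2,2-dimethyl-5-(prop-1-en-2-yl)-1,3-dioxolan-4-yl]methyl trifluoromethanesulfonate
Conditions: Tf2O (1.2 equiv), 2,6-lutidine (1.5 equiv), CH2Cl2, −78 °C; cold aqueous work-up, crude 6 used at once
Reagents that add atoms: trifluoromethanesulfonic anhydride, O=S(=O)(OS(=O)(=O)C(F)(F)F)C(F)(F)F
Why: Sulfonylation of the unhindered primary alcohol at low temperature with a hindered pyridine base supplies the leaving group needed at a β-oxygenated primary carbon where tosylates and halides react sluggishly; the alkene and acetonide are inert under these buffered conditions.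

Step 5
Reactants: 6 [(4S,5S)-2,2-dimethyl-5-(prop-1-en-2-yl)-1,3-dioxolan-4-yl]methyl trifluoromethanesulfonate
Product: 7 trimethyl{3-[(4S,5S)-2,2-dimethyl-5-(prop-1-en-2-yl)-1,3-dioxolan-4-yl]prop-1-yn-1-yl}silane
Conditions: Me3SiC≡CH (2.0 equiv), n-BuLi (1.9 equiv), THF, −78 °C; then 6, DMPU, −78 to −20 °C
Reagents that add atoms: ethynyltrimethylsilane, C#C[Si](C)(C)C
Why: SN2 alkylation of a lithium acetylide by a primary triflate in THF/DMPU, a reliable reaction for dioxolan-4-ylmethyl triflates; the silyl cap keeps the acetylide monofunctional and the stereocentres are not involved.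

Step 6
Reactants: 7 trimethyl{3-[(4S,5S)-2,2-dimethyl-5-(prop-1-en-2-yl)-1,3-dioxolan-4-yl]prop-1-yn-1-yl}silane
Product: 9 (3S,4S)-2-methylhept-1-en-6-yne-3,4-diol, via silylalkyne diol 8 (not isolated)
Conditions: p-TsOH·H2O (0.2 equiv), MeOH, 50 °C; then K2CO3 (2 equiv), rt
Reagents that add atoms: none
Why: Acid-catalysed transketalisation to methanol frees the syn-diol, and base-mediated methanolysis of the C(sp)–Si bond in the same flask unmasks the terminal alkyne; the acetonide is removed here because AlMe3 can open it and a late acidic removal would endanger the allylic aryl ether of the target.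

Step 7
Reactants: 9 (3S,4S)-2-methylhept-1-en-6-yne-3,4-diol
Product: 10 (3S,4S)-3,4-bis[(tert-butyldimethylsilyl)oxy]-2-methylhept-1-en-6-yne
Conditions: TBSOTf (2.6 equiv), 2,6-lutidine (4 equiv), CH2Cl2, 0 °C to rt
Reagents that add atoms: tert-butyldimethylsilyl trifluoromethanesulfonate, CC(C)(C)[Si](C)(C)OS(=O)(=O)C(F)(F)F
Why: Silylation of a hindered vicinal secondary diol with the silyl triflate and 2,6-lutidine; the terminal alkyne is not silylated under these conditions, and the bis-silyl ether is inert to AlMe3 and n-BuLi yet removable with fluoride at the end.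

Step 8
Reactants: 10 (3S,4S)-3,4-bis[(tert-butyldimethylsilyl)oxy]-2-methylhept-1-en-6-yne
Product: 13 (2E,5S,6S)-5,6-bis[(tert-butyldimethylsilyl)oxy]-3,7-dimethylocta-2,7-dien-1-ol, via alkenyldimethylalane 11 (not isolated), via lithium alkenylalanate 12 (not isolated)
Conditions: AlMe3 (2.0 equiv), Cp2ZrCl2 (0.25 equiv), CH2Cl2, 0 °C to rt; volatiles removed in vacuo; n-BuLi (1.0 equiv), hexane/THF, −78 °C; (CH2O)n (5 equiv), −78 °C to rt; aq. potassium sodium tartrate
Reagents that add atoms: trimethylaluminium, C[Al](C)C; formaldehyde from paraformaldehyde, C=O; n-butyllithium, [Li]CCCC (its atoms stay only in 12)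
Why: Cp2ZrCl2 and AlMe3 form a methylzirconocene–aluminium species that delivers CH3 and metal to the same face of the terminal alkyne, methyl to the substituted carbon C3' and metal to the terminal carbon C2', and transmetalation to aluminium gives alkenylalane 11 while the zirconocene re-enters the cycle. n-BuLi turns 11 into the more nucleophilic alanate 12, whose alkenyl group adds to monomeric formaldehyde with retention at C2', which leaves the C3' methyl and C1' on the same side of the double bond (E). The closest known reaction type is the zirconocene-catalysed methylalumination of terminal alkynes with formaldehyde capture of the alkenylalanate, the standard entry to (E)-3-methylalk-2-en-1-ols, including those from homopropargylic silyl ethers. No ring closes and no stereocentre is created; C5' and C6' are spectators. The step needs regioselectivity, syn-stereoselectivity and chemoselectivity: the first two are intrinsic to a monosubstituted alkyne under this catalysis, the unactivated 1,1-disubstituted C7'=C8' alkene should stay outside the carbometalation manifold of the achiral zirconocene at room temperature, and the bulky silyl ethers are not opened by AlMe3 as an acetonide could be. The coumarin lactone is brought in only after all organometallic chemistry is finished.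

Step 9
Reactants: 13 (2E,5S,6S)-5,6-bis[(tert-butyldimethylsilyl)oxy]-3,7-dimethylocta-2,7-dien-1-ol; 14 7-hydroxy-8-methoxy-2H-chromen-2-one (7-hydroxy-8-methoxycoumarin)
Product: 15 7-{[(2E,5S,6S)-5,6-bis[(tert-butyldimethylsilyl)oxy]-3,7-dimethylocta-2,7-dien-1-yl]oxy}-8-methoxy-2H-chromen-2-one
Conditions: PPh3 (1.3 equiv), DIAD (1.3 equiv), THF, 0 °C to rt
Reagents that add atoms: none
Why: Mitsunobu etherification: the acidic 7-hydroxyl (pKa about 8) protonates the betaine and its phenoxide displaces the alkoxyphosphonium at the primary allylic carbon in an SN2 sense, attack at the fully substituted C3' (SN2') being sterically disfavoured, so the E-geometry and the silyl ethers should be retained.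

Step 10
Reactants: 15 7-{[(2E,5S,6S)-5,6-bis[(tert-butyldimethylsilyl)oxy]-3,7-dimethylocta-2,7-dien-1-yl]oxy}-8-methoxy-2H-chromen-2-one
Product: 16 7-{[(2E,5S,6S)-5,6-dihydroxy-3,7-dimethylocta-2,7-dien-1-yl]oxy}-8-methoxy-2H-chromen-2-one
Conditions: Bu4NF (4 equiv), AcOH (4 equiv), THF, 0 °C to rt
Reagents that add atoms: none
Why: Fluoride-induced cleavage of both silyl ethers driven by the Si–F bond; acetic acid buffering keeps the medium from opening the coumarin lactone, and the allylic aryl ether, the alkenes and both carbinol centres are inert to fluoride.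

**Compound list**
1 | dimethyl (4R,5R)-2,2-dimethyl-1,3-dioxolane-4,5-dicarboxylate (dimethyl 2,3-O-isopropylidene-L-tartrate) | COC(=O)[C@@H]1OC(C)(C)O[C@H]1C(=O)OC | starting material
2 | methyl (4R,5S)-5-(hydroxymethyl)-2,2-dimethyl-1,3-dioxolane-4-carboxylate | COC(=O)[C@@H]1OC(C)(C)O[C@H]1CO | intermediate
3 | (4R,5S)-5-(hydroxymethyl)-N-methoxy-N,2,2-trimethyl-1,3-dioxolane-4-carboxamide | CON(C)C(=O)[C@@H]1OC(C)(C)O[C@H]1CO | intermediate (not isolated)
4 | 1-[(4R,5S)-5-(hydroxymethyl)-2,2-dimethyl-1,3-dioxolan-4-yl]ethan-1-one | CC(=O)[C@@H]1OC(C)(C)O[C@H]1CO | intermediate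
5 | [(4S,5S)-2,2-dimethyl-5-(prop-1-en-2-yl)-1,3-dioxolan-4-yl]methanol | C=C(C)[C@@H]1OC(C)(C)O[C@H]1CO | intermediate
6 | [(4S,5S)-2,2-dimethyl-5-(prop-1-en-2-yl)-1,3-dioxolan-4-yl]methyl trifluoromethanesulfonate | C=C(C)[C@@H]1OC(C)(C)O[C@H]1COS(=O)(=O)C(F)(F)F | intermediate
7 | trimethyl{3-[(4S,5S)-2,2-dimethyl-5-(prop-1-en-2-yl)-1,3-dioxolan-4-yl]prop-1-yn-1-yl}silane | C=C(C)[C@@H]1OC(C)(C)O[C@H]1CC#C[Si](C)(C)C | intermediate
8 | (3S,4S)-2-methyl-7-(trimethylsilyl)hept-1-en-6-yne-3,4-diol | C=C(C)[C@H](O)[C@@H](O)CC#C[Si](C)(C)C | intermediate (not isolated)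
9 | (3S,4S)-2-methylhept-1-en-6-yne-3,4-diol | C=C(C)[C@H](O)[C@@H](O)CC#C | intermediate
10 | (3S,4S)-3,4-bis[(tert-butyldimethylsilyl)oxy]-2-methylhept-1-en-6-yne | C=C(C)[C@H](O[Si](C)(C)C(C)(C)C)[C@@H](O[Si](C)(C)C(C)(C)C)CC#C | intermediate
11 | [(1E,4S,5S)-4,5-bis[(tert-butyldimethylsilyl)oxy]-2,6-dimethylhepta-1,6-dien-1-yl]dimethylalumane | C=C(C)[C@H](O[Si](C)(C)C(C)(C)C)[C@@H](O[Si](C)(C)C(C)(C)C)C/C(C)=C/[Al](C)C | intermediate (not isolated)
12 | lithium butyl[(1E,4S,5S)-4,5-bis[(tert-butyldimethylsilyl)oxy]-2,6-dimethylhepta-1,6-dien-1-yl]dimethylaluminate | [Li+].C=C(C)[C@H](O[Si](C)(C)C(C)(C)C)[C@@H](O[Si](C)(C)C(C)(C)C)C/C(C)=C/[Al-](C)(C)CCCC | intermediate (not isolated)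
13 | (2E,5S,6S)-5,6-bis[(tert-butyldimethylsilyl)oxy]-3,7-dimethylocta-2,7-dien-1-ol | C=C(C)[C@H](O[Si](C)(C)C(C)(C)C)[C@@H](O[Si](C)(C)C(C)(C)C)C/C(C)=C/CO | intermediate
14 | 7-hydroxy-8-methoxy-2H-chromen-2-one (7-hydroxy-8-methoxycoumarin) | COc1c(O)ccc2ccc(=O)oc12 | starting material
15 | 7-{[(2E,5S,6S)-5,6-bis[(tert-butyldimethylsilyl)oxy]-3,7-dimethylocta-2,7-dien-1-yl]oxy}-8-methoxy-2H-chromen-2-one | C=C(C)[C@H](O[Si](C)(C)C(C)(C)C)[C@@H](O[Si](C)(C)C(C)(C)C)C/C(C)=C/COc1ccc2ccc(=O)oc2c1OC | intermediate
16 | 7-{[(2E,5S,6S)-5,6-dihydroxy-3,7-dimethylocta-2,7-dien-1-yl]oxy}-8-methoxy-2H-chromen-2-one (CNP0214345.1) | C=C(C)[C@H](O)[C@@H](O)C/C(C)=C/COc1ccc2ccc(=O)oc2c1OC | target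

**Step count**
Total: 10 steps. Longest linear sequence: 10 steps (1 to 16); coumarin 14 enters at step 9 as purchased.

**Steps most likely to fail, with fallbacks**

Step 8. The alanate may capture formaldehyde inefficiently, through slow depolymerisation of paraformaldehyde or protonolysis of the carbon–aluminium bond, which would leave the methylated chain without C1'. The fallback sets out from 10. The same methylalumination is run to alkenylalane 11, which is treated directly with ethyl chloroformate, a known acylation of alkenylalanes. This should give ethyl (2E,5S,6S)-5,6-bis[(tert-butyldimethylsilyl)oxy]-3,7-dimethylocta-2,7-dienoate F1 with the same alkene geometry. Reduction with i-Bu2AlH in CH2Cl2 at −78 °C then rejoins the route at 13.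

Step 1. The reduction is selective only by rate and statistics, so over-reduction to the diol and incomplete conversion may erode the material balance. The fallback sets out from 1. KOH (1.0 equiv) in MeOH should stop at the half ester, (4R,5R)-5-(methoxycarbonyl)-2,2-dimethyl-1,3-dioxolane-4-carboxylic acid F2, because the carboxylate shields the second ester from hydroxide. BH3·SMe2 in THF at 0 °C then reduces the acid in preference to the ester and rejoins the route at 2.

Step 5. The triflate may decompose, or base-induced elimination may compete with substitution at the β-oxygenated, β-branched primary carbon. The fallback sets out from 5. Appel-type iodination (I2, PPh3, imidazole, CH2Cl2) should give the storable electrophile (4R,5S)-4-(iodomethyl)-2,2-dimethyl-5-(prop-1-en-2-yl)-1,3-dioxolane F3. Alkylation with LiC≡CH·H2NCH2CH2NH2 in DMSO at rt should give (4S,5S)-2,2-dimethyl-4-(prop-1-en-2-yl)-5-(prop-2-yn-1-yl)-1,3-dioxolane F4. Acid methanolysis of F4 (p-TsOH·H2O, MeOH, 50 °C) rejoins the route at 9, with no silyl group on the alkyne to remove.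

**Further compounds**
F1 | step 8 | ethyl (2E,5S,6S)-5,6-bis[(tert-butyldimethylsilyl)oxy]-3,7-dimethylocta-2,7-dienoate | C=C(C)[C@H](O[Si](C)(C)C(C)(C)C)[C@@H](O[Si](C)(C)C(C)(C)C)C/C(C)=C/C(=O)OCC
F2 | step 1 | (4R,5R)-5-(methoxycarbonyl)-2,2-dimethyl-1,3-dioxolane-4-carboxylic acid | COC(=O)[C@@H]1OC(C)(C)O[C@H]1C(=O)O
F3 | step 5 | (4R,5S)-4-(iodomethyl)-2,2-dimethyl-5-(prop-1-en-2-yl)-1,3-dioxolane | C=C(C)[C@@H]1OC(C)(C)O[C@H]1CI
F4 | step 5 | (4S,5S)-2,2-dimethyl-4-(prop-1-en-2-yl)-5-(prop-2-yn-1-yl)-1,3-dioxolane | C=C(C)[C@@H]1OC(C)(C)O[C@H]1CC#C
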